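The plan cuts two neighbouring bonds of the benzenoid ring of the chromene at once: C5–O and C6–C(=O). A C5≡C6 aryne inserts formally into the C–O bond of 3-phenylpropanoic acid. The chelated ortho-hydroxy ketone and the whole dihydrochalcone side chain therefore arrive in one operation, and no ring is closed. The step exploits the ortho relationship of the C5 hydroxyl and the C6 ketone, together with the C7 methoxy group on the other side of C6, which sends the carboxylate oxygen to C5. The precursor is the finished 2,2-dimethyl-2H-chromene bearing C5–SiMe3, C6–OTf, C7–OMe and a methoxymethyl-protected O8. It is assembled by three successive directed lithiations (C8, C6, C5).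

Key step: step 8

Remark on the chemistry: the target has no stereocentre, and its only non-aromatic double bond (C3=C4) is held cis by the pyran ring, so no configuration has to be set. Chromene numbering is used throughout (O1, C2, C3, C4, C4a, C5–C8, C8a).

Design note: silicon is brought to C5 by carbamate-directed lithiation, not through an aryl bromide. An electrophilic bromine source would have to distinguish the ring from the electron-rich C3=C4 olefin and from an easily oxidised para-alkoxyphenol. The step count is the same either way.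

Step 1
Reactants: 1 3-methoxyphenol; 2 3-methylbut-2-enal
Product: 4 7-methoxy-2,2-dimethyl-2H-chromene, via ortho-quinone methide 3 (not isolated)
Conditions: PhB(OH)2, AcOH, toluene, reflux, azeotropic removal of water
Reagents that add atoms: none
Why: In this boronic-acid-mediated phenol–enal chromene annulation, phenylboronic acid holds phenol and enal together so that the aldol-type C–C bond forms only ortho to the hydroxyl, at the less hindered carbon para to the methoxy group, and loss of water gives 3, which closes the pyran ring by oxa-6π electrocyclisation.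

Step 2
Reactants: 4 7-methoxy-2,2-dimethyl-2H-chromene
Product: 7 7-methoxy-2,2-dimethyl-2H-chromen-8-ol, via 8-lithiochromene 5 (not isolated), via lithium aryltrimethoxyborate 6 (not isolated)
Conditions: n-BuLi, THF, 0 °C to rt; B(OMe)3, −78 °C to rt; 30% aq H2O2, AcOH, 0 °C
Reagents that add atoms: hydrogen peroxide, OO
Why: This is a directed ortho-metalation in which C8–H, lying between the ether oxygens O1 and O7, is the most acidic and best coordinated site, and borylation followed by peroxide oxidation (1,2-aryl shift from boron to oxygen) should turn C–Li into C–OH without touching the olefin.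

Step 3
Reactants: 7 7-methoxy-2,2-dimethyl-2H-chromen-8-ol
Product: 8 7-methoxy-8-(methoxymethoxy)-2,2-dimethyl-2H-chromene
Conditions: NaH, MOMCl, THF, 0 °C to rt
Reagents that add atoms: chloromethyl methyl ether, COCCl
Why: Williamson-type O-alkylation of the sodium phenoxide with the reactive α-chloro ether gives an acetal that withstands organolithiums, amine bases and fluoride and leaves under mild acid.

Step 4
Reactants: 8 7-methoxy-8-(methoxymethoxy)-2,2-dimethyl-2H-chromene
Product: 11 7-methoxy-8-(methoxymethoxy)-2,2-dimethyl-2H-chromen-6-ol, via 6-lithiochromene 9 (not isolated), via lithium aryltrimethoxyborate 10 (not isolated)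
Conditions: n-BuLi, TMEDA, Et2O, 0 °C to rt; B(OMe)3, −78 °C to rt; 30% aq H2O2, AcOH, 0 °C
Reagents that add atoms: hydrogen peroxide, OO
Why: This is a directed ortho-metalation of a 1,2,3-trialkoxyarene in which, with C8 filled, the only proton ortho to an oxygen director is C6–H beside the C7 methoxy group (the analogue of the 4-lithiation of 1,2,3-trimethoxybenzene), and borylation–oxidation again delivers the phenol.

Step 5
Reactants: 11 7-methoxy-8-(methoxymethoxy)-2,2-dimethyl-2H-chromen-6-ol
Product: 12 7-methoxy-8-(methoxymethoxy)-2,2-dimethyl-2H-chromen-6-yl N-isopropylcarbamate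
Conditions: i-PrNCO, Et3N (cat.), CH2Cl2, rt
Reagents that add atoms: isopropyl isocyanate, CC(C)N=C=O
Why: Base-catalysed addition of the phenol to the isocyanate gives a secondary carbamate, a strong metalation director that can later be removed under mild E1cB conditions.

Step 6
Reactants: 12 7-methoxy-8-(methoxymethoxy)-2,2-dimethyl-2H-chromen-6-yl N-isopropylcarbamate
Product: 16 7-methoxy-8-(methoxymethoxy)-2,2-dimethyl-5-(trimethylsilyl)-2H-chromen-6-yl N-isopropylcarbamate, via N-silyl carbamate 13 (not isolated), via C5-lithio carbamate 14 (not isolated), via C5-silyl N-silyl carbamate 15 (not isolated)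
Conditions: TBSOTf, TMEDA, Et2O, 0 °C to rt; s-BuLi, TMEDA, −78 °C; TMSCl, −78 °C to rt; 10% aq citric acid work-up
Reagents that add atoms: chlorotrimethylsilane, C[Si](C)(C)Cl
Why: In this carbamate-directed ortho-metalation after transient N-silylation, C5–H is the only aromatic hydrogen left and sits ortho to the strongest director, so lithiation and a cold chlorosilane quench should place silicon on C5 before any carbamoyl migration, and the N–Si bond is hydrolysed on work-up.

Step 7
Reactants: 16 7-methoxy-8-(methoxymethoxy)-2,2-dimethyl-5-(trimethylsilyl)-2H-chromen-6-yl N-isopropylcarbamate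
Product: 18 7-methoxy-8-(methoxymethoxy)-2,2-dimethyl-5-(trimethylsilyl)-2H-chromen-6-yl trifluoromethanesulfonate, via silylphenol 17 (not isolated)
Conditions: Et2NH, DBU, MeCN, 40 °C; then PhNTf2, rt
Reagents that add atoms: N-phenylbis(trifluoromethanesulfonimide), O=S(=O)(N(c1ccccc1)S(=O)(=O)C(F)(F)F)C(F)(F)F
Why: In this one-pot carbamate cleavage–triflation, DBU triggers E1cB loss of isopropyl isocyanate, which diethylamine traps as a urea, and the liberated hindered phenoxide of 17 is sulfonylated in the same flask by the mild triflyl donor.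

Step 8
Reactants: 18 7-methoxy-8-(methoxymethoxy)-2,2-dimethyl-5-(trimethylsilyl)-2H-chromen-6-yl trifluoromethanesulfonate; 19 3-phenylpropanoic acid
Product: 22 1-[5-hydroxy-7-methoxy-8-(methoxymethoxy)-2,2-dimethyl-2H-chromen-6-yl]-3-phenylpropan-1-one, via C5≡C6 aryne 20 (not isolated), via C6 carbanion ester 21 (not isolated)
Conditions: 19 (1.5 equiv), CsF (4 equiv), THF, 125 °C, sealed tube
Reagents that add atoms: none
Why: Fluoride attacks the C5 silicon and the C6 triflate is expelled, releasing aryne 20 slowly because CsF is barely soluble in THF. The carboxylate of 19 adds through oxygen to C5, which puts the charge of 21 on C6, and this carbanion attacks the neighbouring ester carbonyl through a four-membered transition state (an anionic O-to-C acyl migration related to the anionic Fries rearrangement) to leave the C5 phenoxide, which is protonated to the hydrogen-bonded ketone 22. The reaction type is the known formal insertion of arynes into the C–O bond of carboxylic acids to give ortho-hydroxyaryl ketones, which is regioselective for arynes of the 3-methoxy type. No ring is closed and no stereocentre is created. The first selectivity needed is attack at C5 and not C6, secured by the inductively withdrawing C7 methoxy group, which widens the internal aryne angle at C5 and stabilises charge at C6, an effect expected to outweigh the bulk of the vinyl-bearing C4a. The second is acyl shift faster than protonation of C6, which the ethereal solvent, the high temperature and only a small excess of acid are chosen to favour.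

Step 9
Reactants: 22 1-[5-hydroxy-7-methoxy-8-(methoxymethoxy)-2,2-dimethyl-2H-chromen-6-yl]-3-phenylpropan-1-one
Product: 23 flemistrictin D, 1-(5,8-dihydroxy-7-methoxy-2,2-dimethyl-2H-chromen-6-yl)-3-phenylpropan-1-one
Conditions: 3 M aq HCl, MeOH, 45 °C, under argon
Reagents that add atoms: none
Why: Acid-catalysed acetal hydrolysis of the aryl methoxymethyl ether runs under conditions mild enough for the 2,2-dimethylchromene olefin and the aryl methyl ether, and exclusion of air protects the C5/C8 hydroquinone from oxidation.

Compound list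
1 | 3-methoxyphenol | COc1cccc(O)c1 | starting material
2 | 3-methylbut-2-enal | CC(C)=CC=O | starting material
3 | (6Z)-3-methoxy-6-(3-methylbut-2-en-1-ylidene)cyclohexa-2,4-dien-1-one (formed in situ) | O=C1C=C(OC)C=C/C1=C/C=C(C)C | intermediate
4 | 7-methoxy-2,2-dimethyl-2H-chromene | COc1ccc2C=CC(C)(C)Oc2c1 | intermediate
5 | (7-methoxy-2,2-dimethyl-2H-chromen-8-yl)lithium (formed in situ) | COc1ccc2C=CC(C)(C)Oc2c1[Li] | intermediate
6 | lithium trimethoxy(7-methoxy-2,2-dimethyl-2H-chromen-8-yl)borate (formed in situ) | [Li+].COc1ccc2C=CC(C)(C)Oc2c1[B-](OC)(OC)OC | intermediate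
7 | 7-methoxy-2,2-dimethyl-2H-chromen-8-ol | COc1ccc2C=CC(C)(C)Oc2c1O | intermediate
8 | 7-methoxy-8-(methoxymethoxy)-2,2-dimethyl-2H-chromene | COc1ccc2C=CC(C)(C)Oc2c1OCOC | intermediate
9 | [7-methoxy-8-(methoxymethoxy)-2,2-dimethyl-2H-chromen-6-yl]lithium (formed in situ) | COc1c([Li])cc2C=CC(C)(C)Oc2c1OCOC | intermediate
10 | lithium trimethoxy[7-methoxy-8-(methoxymethoxy)-2,2-dimethyl-2H-chromen-6-yl]borate (formed in situ) | [Li+].COc1c(cc2C=CC(C)(C)Oc2c1OCOC)[B-](OC)(OC)OC | intermediate
11 | 7-methoxy-8-(methoxymethoxy)-2,2-dimethyl-2H-chromen-6-ol | COc1c(O)cc2C=CC(C)(C)Oc2c1OCOC | intermediate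
12 | 7-methoxy-8-(methoxymethoxy)-2,2-dimethyl-2H-chromen-6-yl N-isopropylcarbamate | COc1c(OC(=O)NC(C)C)cc2C=CC(C)(C)Oc2c1OCOC | intermediate
13 | 7-methoxy-8-(methoxymethoxy)-2,2-dimethyl-2H-chromen-6-yl N-(tert-butyldimethylsilyl)-N-isopropylcarbamate (formed in situ) | COc1c(OC(=O)N(C(C)C)[Si](C)(C)C(C)(C)C)cc2C=CC(C)(C)Oc2c1OCOC | intermediate
14 | 5-lithio derivative of 13 (formed in situ) | COc1c(OC(=O)N(C(C)C)[Si](C)(C)C(C)(C)C)c([Li])c2C=CC(C)(C)Oc2c1OCOC | intermediate
15 | 5-(trimethylsilyl) derivative of 13 (formed in situ) | COc1c(OC(=O)N(C(C)C)[Si](C)(C)C(C)(C)C)c([Si](C)(C)C)c2C=CC(C)(C)Oc2c1OCOC | intermediate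
16 | 7-methoxy-8-(methoxymethoxy)-2,2-dimethyl-5-(trimethylsilyl)-2H-chromen-6-yl N-isopropylcarbamate | COc1c(OC(=O)NC(C)C)c([Si](C)(C)C)c2C=CC(C)(C)Oc2c1OCOC | intermediate
17 | 7-methoxy-8-(methoxymethoxy)-2,2-dimethyl-5-(trimethylsilyl)-2H-chromen-6-ol (formed in situ) | COc1c(O)c([Si](C)(C)C)c2C=CC(C)(C)Oc2c1OCOC | intermediate
18 | 7-methoxy-8-(methoxymethoxy)-2,2-dimethyl-5-(trimethylsilyl)-2H-chromen-6-yl trifluoromethanesulfonate | COc1c(OCOC)c2c(c([Si](C)(C)C)c1OS(=O)(=O)C(F)(F)F)C=CC(C)(C)O2 | intermediate
19 | 3-phenylpropanoic acid | OC(=O)CCc1ccccc1 | starting material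
20 | 5,6-didehydro-7-methoxy-8-(methoxymethoxy)-2,2-dimethyl-2H-chromene (aryne, formed in situ) | COC1=C(OCOC)C2=C(C#C1)C=CC(C)(C)O2 | intermediate
21 | cesium 7-methoxy-8-(methoxymethoxy)-2,2-dimethyl-5-(3-phenylpropanoyloxy)-2H-chromen-6-ide (formed in situ) | [Cs+].COc1[c-]c(OC(=O)CCc3ccccc3)c2C=CC(C)(C)Oc2c1OCOC | intermediate
22 | 1-[5-hydroxy-7-methoxy-8-(methoxymethoxy)-2,2-dimethyl-2H-chromen-6-yl]-3-phenylpropan-1-one | COc1c(OCOC)c2c(c(O)c1C(=O)CCc1ccccc1)C=CC(C)(C)O2 | intermediate
23 | flemistrictin D, 1-(5,8-dihydroxy-7-methoxy-2,2-dimethyl-2H-chromen-6-yl)-3-phenylpropan-1-one | COc1c(O)c2c(c(O)c1C(=O)CCc1ccccc1)C=CC(C)(C)O2 | target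

Total step count: 9. Longest linear sequence: 9 steps (from 1 to 23).

Steps most likely to fail

Step 8. The C6 carbanion may be protonated before the acyl group migrates, so that the process stops at O-arylation. Capture of the aryne by the electron-rich C3=C4 olefin of a second molecule, or erosion of the C5/C6 regioselectivity, would also lower the return. The fallback separates O-arylation from C-acylation.
- Setting out from 18, CsF in MeCN at room temperature with 19 is the plain O-arylation of a carboxylic acid by an aryne, in which the carbanion is protonated faster than it attacks the ester. It should give 7-methoxy-8-(methoxymethoxy)-2,2-dimethyl-2H-chromen-5-yl 3-phenylpropanoate F1.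
- Methanolysis with K2CO3 in MeOH should free 7-methoxy-8-(methoxymethoxy)-2,2-dimethyl-2H-chromen-5-ol F2.
- NaH and MOMCl should give 7-methoxy-5,8-bis(methoxymethoxy)-2,2-dimethyl-2H-chromene F3.
- n-BuLi in THF at 0 °C should remove the only aromatic proton, C6–H between two oxygen directors, to give [7-methoxy-5,8-bis(methoxymethoxy)-2,2-dimethyl-2H-chromen-6-yl]lithium F4.
- Acylation with purchased N-methoxy-N-methyl-3-phenylpropanamide should give 1-[7-methoxy-5,8-bis(methoxymethoxy)-2,2-dimethyl-2H-chromen-6-yl]-3-phenylpropan-1-one F5.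
- Aqueous HCl in MeOH removes both acetals, so the sequence comes back to the route at 23.

Step 4. Deprotonation at C6 depends on a single methoxy director that is twisted by its neighbour. Metalation may therefore be slow, and the alkyllithium may instead add to the styrene-like C3=C4 bond. The fallback installs the C6 handle by electrophilic substitution instead of deprotonation. Setting out from 8, NBS in MeCN at −20 °C should brominate the most nucleophilic ring position (para to O1, ortho to O7) to give 6-bromo-7-methoxy-8-(methoxymethoxy)-2,2-dimethyl-2H-chromene F6. Bromine–lithium exchange with n-BuLi in THF at −78 °C comes back to the route at 9, which is borylated and oxidised as before.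

Step 6. The silyl triflate used for the transient N-protection may attack the methoxymethyl acetal, or the N-silyl carbamate may fragment before C5 is metalated. The fallback reaches the C–Si bond by halogenation and a retro-Brook shift.
- Setting out from 11, NBS in CH2Cl2 at −78 °C should brominate the only free ring position to give 5-bromo-7-methoxy-8-(methoxymethoxy)-2,2-dimethyl-2H-chromen-6-ol F7.
- (Me3Si)2NH in refluxing THF should give [5-bromo-7-methoxy-8-(methoxymethoxy)-2,2-dimethyl-2H-chromen-6-yl]oxy(trimethyl)silane F8.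
- n-BuLi in THF at −78 °C should give [7-methoxy-8-(methoxymethoxy)-2,2-dimethyl-6-(trimethylsilyloxy)-2H-chromen-5-yl]lithium F9.
- The O-to-C silyl migration of F9 should give lithium 7-methoxy-8-(methoxymethoxy)-2,2-dimethyl-5-(trimethylsilyl)-2H-chromen-6-olate F10.
- Addition of Tf2O at −78 °C comes back to the route at 18.

Further compounds
F1 | step 8 | 7-methoxy-8-(methoxymethoxy)-2,2-dimethyl-2H-chromen-5-yl 3-phenylpropanoate | COc1cc(OC(=O)CCc3ccccc3)c2C=CC(C)(C)Oc2c1OCOC
F2 | step 8 | 7-methoxy-8-(methoxymethoxy)-2,2-dimethyl-2H-chromen-5-ol | COc1cc(O)c2C=CC(C)(C)Oc2c1OCOC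
F3 | step 8 | 7-methoxy-5,8-bis(methoxymethoxy)-2,2-dimethyl-2H-chromene | COc1cc(OCOC)c2C=CC(C)(C)Oc2c1OCOC
F4 | step 8 | [7-methoxy-5,8-bis(methoxymethoxy)-2,2-dimethyl-2H-chromen-6-yl]lithium | COc1c([Li])c(OCOC)c2C=CC(C)(C)Oc2c1OCOC
F5 | step 8 | 1-[7-methoxy-5,8-bis(methoxymethoxy)-2,2-dimethyl-2H-chromen-6-yl]-3-phenylpropan-1-one | COc1c(C(=O)CCc3ccccc3)c(OCOC)c2C=CC(C)(C)Oc2c1OCOC
F6 | step 4 | 6-bromo-7-methoxy-8-(methoxymethoxy)-2,2-dimethyl-2H-chromene | COc1c(Br)cc2C=CC(C)(C)Oc2c1OCOC
F7 | step 6 | 5-bromo-7-methoxy-8-(methoxymethoxy)-2,2-dimethyl-2H-chromen-6-ol | COc1c(O)c(Br)c2C=CC(C)(C)Oc2c1OCOC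
F8 | step 6 | [5-bromo-7-methoxy-8-(methoxymethoxy)-2,2-dimethyl-2H-chromen-6-yl]oxy(trimethyl)silane | COc1c(O[Si](C)(C)C)c(Br)c2C=CC(C)(C)Oc2c1OCOC
F9 | step 6 | [7-methoxy-8-(methoxymethoxy)-2,2-dimethyl-6-(trimethylsilyloxy)-2H-chromen-5-yl]lithium | COc1c(O[Si](C)(C)C)c([Li])c2C=CC(C)(C)Oc2c1OCOC
F10 | step 6 | lithium 7-methoxy-8-(methoxymethoxy)-2,2-dimethyl-5-(trimethylsilyl)-2H-chromen-6-olate | [Li+].COc1c([O-])c([Si](C)(C)C)c2C=CC(C)(C)Oc2c1OCOC
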